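In a one-step world substrate and reagent give target and stop, so the target equals the smaller charge, the limiting reagent. We want the target at the end of each flask.

| flask | substrate | reagent | initiator | remark | time |
|---|---|---|---|---|---|
| Tuesday's | 1.1 mM | 28.8 mM | 0.74 mM | run made earlier |  |
| Friday's | 110 mM | 28.8 mM | 0.74 mM | run made earlier |  |
| oak | 0.80 mM | 28.8 mM | 0.74 mM |  | 6.0 h |
| cedar | 2.5 mM | 28.8 mM | 0.74 mM |  | 6.0 h |
| maple | 8.0 mM | 28.8 mM | 0.74 mM |  | 6.0 h |
| larch | 25 mM | 28.8 mM | 0.74 mM |  | 6.0 h |
| ash | 80 mM | 28.8 mM | 0.74 mM |  | 6.0 h |

| Tuesday's: time / h | Tuesday's: target / % | Friday's: time / h | Friday's: target / % |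
|---|---|---|---|
| 1.00 | 65.8 | 0.333 | 23.0 |
| 2.00 | 47.0 | 0.833 | 16.2 |
| 3.00 | 29.7 | 2.00 | 10.3 |
| 4.00 | 19.2 | 4.00 | 2.9 |

(scatter of a reading: 1 percentage point)
- the numbers in the tables scatter with a standard deviation of 1 percentage point
- steps under discussion: 2 initiating radical -> ended chains; initiator -> 2 initiating radical; reagent + chain carrier -> target + initiating radical; substrate + initiating radical -> chain carrier; target -> over-reaction product
- "hardly changes" means that all values lie within two and a half points (for a concentration: within two and a half percent of the largest)
- [target] at the end for oak, cedar, maple, larch, ash, in this order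
- the course of these numbers from the first flask to the last (falls all the way / hardly changes / falls, then rises / rises all the way / rises, then falls)

Step 1. With the main step by itself, the target follows the substrate charge up to larch, whose substrate charge of 25 mM is less than the reagent charge, and ash, whose substrate charge is more than the reagent charge, stops at 28.8 mM.

Step 2. We add the over-reaction. Tuesday's readings from 2.00 h to 4.00 h fall with a first-order constant of 0.448 h⁻¹. In this picture the row scales with the limiting charge, and ash still ends above larch by a factor of 1.15.

Step 3. We add the time the chain needs to make the target. Running that decay line back to the full charge gives a making lag of 0.313 h on Tuesday. Friday's first reading, set against the reagent charge, gives 0.0435 h. Target made later is younger at the end, so a flask with a smaller charge can catch up. We call the break-even head start 0.316 h the difference in making lag at which larch's smaller charge exactly offsets the extra target in ash: the logarithm of the ratio of the two limiting charges, divided by the decay constant.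

Giving larch Tuesday's lag and ash Friday's, we read a head start of 0.270 h, which is less than the break-even value. The gap of 0.0460 h is smaller than the 0.0971 h that one point of scatter moves Friday's lag. Our reckoning therefore puts larch and ash level within the readings, and it does not commit to a last rise.

The forecast gave 0.061 mM, 0.19 mM, 0.61 mM, 1.9 mM and 2.2 mM, with the course rises all the way, "levelling off once reagent becomes limiting". Here it differs from our reckoning, which leaves the last step open.

The flasks gave 0.0594 mM, 0.186 mM, 0.594 mM, 1.86 mM and 1.81 mM: rises, then falls.

    2 initiating radical → ended chains (k = 8.80 × 10⁶ M⁻¹ s⁻¹)
    initiator → 2 initiating radical (k = 4.30 × 10⁻⁵ s⁻¹)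
    reagent + chain carrier → target + initiating radical (k = 6600 M⁻¹ s⁻¹)
    substrate + initiating radical → chain carrier (k = 12000 M⁻¹ s⁻¹)
    target → over-reaction product (k = 1.30 × 10⁻⁴ s⁻¹)

In oak the reagent step had 99.9% of its turnover up to the end behind it by 3.00 h, while the turning of target into over-reaction product, half-life 1.5 h, went on to the end. In ash the reagent stood at 0% at the end with substrate at 62.9%, and the target was 6.28% of the reagent charge, against 7.44% of the substrate charge in larch. That is a head start of 0.377 h for larch, more than the break-even 0.316 h. Maple, by the same reckoning, needed 2.86 h to pass ash and held 0.372 h.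

All runs were computed with made-up constants; scatter was added.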